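The data were computed on assumed constants, noise included.

Read the flat end of each run first, then ask how much solid substrate the protic impurity spares.

| setting | south-east | south | flask |
|---|---|---|---|
| solid substrate | 0.40 M | 0.40 M | 0.40 M |
| protic impurity | 0.020 M | 0.040 M | 0.0200 M |
| remark | the very flask that is asked about, followed so far | run made earlier |  |
| time |  |  | 25 h |

- south-east (time / h: solid substrate / %, target / %): 0.667: 32.9, 29.4; 2.00: 0.1, 69.8; 4.00: 0, 76.8; 5.00: 0, 76.2; 8.00: 0, 76.7; 10.0: 0, 76.9
- south (time / h: solid substrate / %, target / %): 0.667: 30.6, 29.7; 2.00: 0.6, 66.4; 4.00: 0.4, 71.5; 5.00: 0, 72.6; 8.00: 1.1, 73.1; 10.0: 0.7, 71.5

(each reading ± 0.5 percentage points)

- given per volume of solution although it is solid: solid substrate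
- at the start none of the solid substrate is in solution
- what has only dissolved of solid substrate counts as not reacted
- the reaction counts as stopped when no species that holds the solid substrate changes by six tenths of a point or more over the second half of the time
- what has gone from starting material into another species counts as reacted, even if it can come back
- starting material means what is dissolved; the solid is not counted in it

- which holds at 25 h: what has brought the reaction to rest, or that it has not come to rest (for what has run out or reacted, a solid counts together with what of it has only dissolved) (all of the solid substrate has reacted / it is still moving / forward and back rates have come level)
- part of the solid substrate that has turned into other species by 25 h (what has only dissolved does not count)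
- how much target there is at 25 h, in percent of the solid substrate charged
- how much starting material there is at 25 h, in percent of the solid substrate charged

The asked flask is the south-east run followed on to 25 h. Its target stands flat from 4.00 h, averaging 76.7%. The south run averages 72.2%.

My own assumption is that each protic impurity takes one substrate. That spares 95.0% of the charge in the south-east run and 90.0% in the south run. Target over spared charge is then 80.7% and 80.2%, 0.50 percentage points apart. Call this the kept share: target per unit of spared charge, as read from the flat ends of the runs.

Now bracket starting material in the asked flask. From above, the whole remainder is starting material: 18.3%, which puts conversion at 81.7%. From below, starting material can stand at zero, with conversion complete. The hand stops there, since flat target readings do not say what the remainder is.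

The forecast says forward and back rates have come level, with conversion 81.7%, target 76.7% and starting material 18.3%. Its ground is that the constant fraction “suggests an equilibrium between starting material and target”. That places it at the upper edge of the bracket.

The flask gives forward and back rates have come level, with conversion 97.4%, target 76.7% and starting material 2.56%, inside the bracket.

    starting material + protic impurity → quenched substrate (k = 1.20 M⁻¹ min⁻¹)
    starting material ⇌ target (K = 30.0, k = 0.170 min⁻¹)
    solid substrate ⇌ starting material, rate k3*(cs3 - [starting material]) while solid is left; crystals form when [starting material] > cs3 (solubility = 26.0 mM, k = 1.00 min⁻¹)
    starting material ⇌ dormant form (K = 5.20, k = 0.450 min⁻¹)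
    starting material ⇌ isomer of the product (K = 0.970, k = 0.0200 min⁻¹)

At 25.0 h the dormant form holds 13.3% of the charge. Quenched substrate stands at 5.00%, and the kept share of what that leaves is 76.7% of target.

Take the neighbour flask with 0.16 M of solid substrate and the same protic impurity. It spares 87.5%, so the kept share gives 70.6% of target. That flask computes to 70.6%.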